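**Plan**

Labels: oxane ring O1, C2 (aryl), C3, C4, C5, C6. The side chain is C1'-C3' outward from C3, and the carbinol carbon on C5 is C7. Ar = 4-(pivaloyloxy)phenyl in all names.
Cuts, in retrosynthetic order: the helper oxygens on C6 and C3'; C5-C7 (aldol); C2'-C3' (alkenylchromium addition); C1'=C2' (iodo-olefination); last, C2-C3 together with O1-C6 (domino aldol/acetalization). This leaves glutaraldehyde, three copies of one protected 4-hydroxybenzaldehyde, and CHI3.
Enabling feature: C1'-C3-C4-C5-C6 is a glutaraldehyde chain, and C2 and C7 are two anti-aldol carbinols related by a hidden twofold axis through C4. The C2 oxygen lies delta to C6, so the first aldol closes the oxane ring by itself and leaves C1' (free formyl) and C6 (hemiacetal) differentiated.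
Forward: the three benzene rings are bought and the oxane is the only ring made (step 2). Its O1-C6 link opens only transiently in step 5 and is fixed as the ether in step 6. C1' is extended (steps 3, 4), C5 is branched (step 5), both helper oxygens leave together (step 6), and the phenols are freed (step 7).
Stereochemistry: all four centres come from L-proline, used twice in the same sense (C2/C3 in step 2, C5/C7 in step 5). The all-cis ring has no all-equatorial chair, so it is fixed during C-C bond formation and not by ring-closure preferences. The E-alkene comes from hydride capture of an allyl cation.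

Key step: step 2

Assumption: C6 (hemiacetal) and C3' (side-chain carbinol) are carried as epimer mixtures, because both centres are erased in step 6.

Step 1
Reactants: 1 4-hydroxybenzaldehyde
Product: 2 4-formylphenyl pivalate
Conditions: PivCl, Et3N, DMAP (cat.), CH2Cl2, 0 °C to rt
Reagents that add atoms: pivaloyl chloride CC(C)(C)C(=O)Cl
Why: O-acylation of the phenol gives an ester that survives amine catalysis, chromium reagents and BF3, raises the electrophilicity of the formyl group for both aldol steps, and keeps the later benzylic C-O bonds from ionising.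

Step 2
Reactants: 2 4-formylphenyl pivalate; 3 glutaraldehyde
Product: 5 (2R,3S)-2-Ar-6-hydroxyoxane-3-carbaldehyde, via open-chain anti aldol 4 (not isolated)
Conditions: 3 (50 wt % in H2O, 3 equiv), L-proline (30 mol %), NMP, 4 °C
Reagents that add atoms: none
Why: L-Proline condenses with one formyl group of 3, which water stores as its cyclic hydrate, to an E-enamine whose carboxylic acid binds the non-enolisable aldehyde 2 in a chair-like hydrogen-bonded transition state, and hydrolysis of the iminium aldolate frees the anti aldol 4. The closest known reaction type is the proline-mediated domino cross-aldol/acetalization of aqueous glutaraldehyde with aromatic aldehydes. The oxane ring closes by 6-exo-trig addition of the new C2 hydroxyl to the C6 formyl group, so that O1-C6 follows C2-C3 in the same flask. C2 (R) and C3 (S) are both set by the catalyst, which exposes the re face of 2 to one face of the enamine, and the anti relation of the aldol is the 2,3-cis relation of the ring, whereas C6 forms as an anomer mixture that is erased in step 6. The step needs cross-aldol over self-aldol, one aldol instead of two, and no epimerisation at C3. These are secured because 2 cannot enolise and is activated by its acyloxy group, because the unbranched formyl group of 4 is masked as the hemiacetal at once, and because the formyl group left on C3 is alpha-branched and slow to form an enamine.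

Step 3
Reactants: 5 (2R,3S)-2-Ar-6-hydroxyoxane-3-carbaldehyde
Product: 6 (2R,3R)-2-Ar-3-[(E)-2-iodoethenyl]oxan-6-ol
Conditions: CHI3, CrCl2, THF-dioxane, 0 °C to rt
Reagents that add atoms: iodoform IC(I)I
Why: In this Takai olefination the geminal dichromium species from CHI3 and CrCl2 adds to the only free formyl group and eliminates to the E-iodoalkene under non-basic conditions, so C3 is not epimerised and the C6 aldehyde stays masked, and any Z isomer is harmless because C1' becomes sp3 in step 6.

Step 4
Reactants: 6 (2R,3R)-2-Ar-3-[(E)-2-iodoethenyl]oxan-6-ol; 2 4-formylphenyl pivalate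
Product: 8 (2R,3R)-2-Ar-3-[(E)-3-Ar-3-hydroxyprop-1-enyl]oxan-6-ol, via alkenylchromium dichloride 7 (not isolated)
Conditions: 2 (2 equiv), CrCl2, NiCl2 (cat.), DMF, rt
Reagents that add atoms: none
Why: In this Nozaki-Hiyama-Kishi reaction nickel-catalysed insertion into the C-I bond and transmetalation give 7, which tolerates hydroxyl and ester groups and adds 1,2 to the excess free aldehyde 2 faster than to the masked C6 aldehyde, and the new carbinol centre C3' forms as an epimer mixture that is erased in step 6.

Step 5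
Reactants: 8 (2R,3R)-2-Ar-3-[(E)-3-Ar-3-hydroxyprop-1-enyl]oxan-6-ol; 2 4-formylphenyl pivalate
Product: 11 (2R,3R,5S)-2-Ar-3-[(E)-3-Ar-3-hydroxyprop-1-enyl]-5-[(R)-Ar(hydroxy)methyl]oxan-6-ol, via ring-opened hydroxy aldehyde 9 (not isolated), via open-chain bis-aldol 10 (not isolated)
Conditions: 2 (3 equiv), L-proline (30 mol %), DMF, 4 °C
Reagents that add atoms: none
Why: This is a proline-catalysed cross-aldol of the same type as step 2, in which the hemiacetal opens reversibly to 9, its unbranched formyl group forms the enamine at C5, the same catalyst enantiomer again gives the anti aldol (C5 and C7 both under catalyst control, the remote C3 centre having little say), and 10 recloses through the C2 hydroxyl because neither the C7 nor the C3' hydroxyl can reach C6 in a five- or six-membered ring.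

Step 6
Reactants: 11 (2R,3R,5S)-2-Ar-3-[(E)-3-Ar-3-hydroxyprop-1-enyl]-5-[(R)-Ar(hydroxy)methyl]oxan-6-ol
Product: 13 (2R,3S,5R)-2-Ar-3-[(E)-3-Ar-prop-2-enyl]-5-[(R)-Ar(hydroxy)methyl]oxane, via oxane diol 12 (not isolated)
Conditions: Et3SiH (10 equiv), BF3·OEt2 (3 equiv), CH2Cl2, -78 to -30 °C
Reagents that add atoms: none
Why: In this ionic hydrogenation (silane/Lewis acid deoxygenation) BF3 ionises the anomeric hydroxyl to the ring oxocarbenium ion and, on warming, the doubly activated C3' hydroxyl to a 1-aryl-3-alkylallyl cation, and Et3SiH delivers hydride to C6 and to the non-benzylic terminus C1' so that the conjugated E-styrene results, while the simple benzylic C7-OH and C2-O1 bonds, deactivated by the acyloxy groups, should stay intact and no stereocentre is touched.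

Step 7
Reactants: 13 (2R,3S,5R)-2-Ar-3-[(E)-3-Ar-prop-2-enyl]-5-[(R)-Ar(hydroxy)methyl]oxane
Product: 14 4-[(2R,3S,5R)-5-[(R)-hydroxy(4-hydroxyphenyl)methyl]-3-[(E)-3-(4-hydroxyphenyl)prop-2-enyl]oxan-2-yl]phenol
Conditions: K2CO3, MeOH, 0 °C to rt; then aq. NH4Cl
Reagents that add atoms: none
Why: Base-mediated transesterification removes the three aryl esters, whose phenoxide leaving groups make them the most labile bonds present, under conditions too mild to form a quinone methide at C2 or C7, so the all-cis arrangement should be kept.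

**Compound list**

1 | 4-hydroxybenzaldehyde | O=Cc1ccc(O)cc1 | starting material
2 | 4-formylphenyl pivalate | CC(C)(C)C(=O)Oc1ccc(C=O)cc1 | intermediate
3 | glutaraldehyde (pentanedial; in water mainly oxane-2,6-diol) | O=CCCCC=O | starting material
4 | (2S)-2-[(R)-Ar(hydroxy)methyl]pentanedial | O=C[C@@H](CCC=O)[C@@H](O)c1ccc(OC(=O)C(C)(C)C)cc1 | intermediate
5 | (2R,3S)-2-Ar-6-hydroxyoxane-3-carbaldehyde (2,3-cis; C6 anomers) | O=C[C@H]1CCC(O)O[C@H]1c1ccc(OC(=O)C(C)(C)C)cc1 | intermediate
6 | (2R,3R)-2-Ar-3-[(E)-2-iodoethenyl]oxan-6-ol | I/C=C/[C@H]1CCC(O)O[C@H]1c1ccc(OC(=O)C(C)(C)C)cc1 | intermediate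
7 | alkenylchromium dichloride derived from 6 | Cl[Cr](Cl)/C=C/[C@H]1CCC(O)O[C@H]1c1ccc(OC(=O)C(C)(C)C)cc1 | intermediate
8 | (2R,3R)-2-Ar-3-[(E)-3-Ar-3-hydroxyprop-1-enyl]oxan-6-ol (C3' epimers) | CC(C)(C)C(=O)Oc1ccc(cc1)C(O)/C=C/[C@H]1CCC(O)O[C@H]1c1ccc(OC(=O)C(C)(C)C)cc1 | intermediate
9 | (4R,5E)-7-Ar-7-hydroxy-4-[(R)-Ar(hydroxy)methyl]hept-5-enal | CC(C)(C)C(=O)Oc1ccc(cc1)C(O)/C=C/[C@@H](CCC=O)[C@@H](O)c1ccc(OC(=O)C(C)(C)C)cc1 | intermediate
10 | (2S,4R,5E)-7-Ar-7-hydroxy-2,4-bis[(R)-Ar(hydroxy)methyl]hept-5-enal | CC(C)(C)C(=O)Oc1ccc(cc1)C(O)/C=C/[C@@H](C[C@@H]([C@@H](O)c1ccc(OC(=O)C(C)(C)C)cc1)C=O)[C@@H](O)c1ccc(OC(=O)C(C)(C)C)cc1 | intermediate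
11 | (2R,3R,5S)-2-Ar-3-[(E)-3-Ar-3-hydroxyprop-1-enyl]-5-[(R)-Ar(hydroxy)methyl]oxan-6-ol | CC(C)(C)C(=O)Oc1ccc(cc1)C(O)/C=C/[C@H]1C[C@@H]([C@@H](O)c2ccc(OC(=O)C(C)(C)C)cc2)C(O)O[C@H]1c1ccc(OC(=O)C(C)(C)C)cc1 | intermediate
12 | (2R,3R,5R)-2-Ar-3-[(E)-3-Ar-3-hydroxyprop-1-enyl]-5-[(R)-Ar(hydroxy)methyl]oxane | CC(C)(C)C(=O)Oc1ccc(cc1)C(O)/C=C/[C@H]1C[C@@H]([C@@H](O)c2ccc(OC(=O)C(C)(C)C)cc2)CO[C@H]1c1ccc(OC(=O)C(C)(C)C)cc1 | intermediate
13 | (2R,3S,5R)-2-Ar-3-[(E)-3-Ar-prop-2-enyl]-5-[(R)-Ar(hydroxy)methyl]oxane (tripivalate of the target) | CC(C)(C)C(=O)Oc1ccc(/C=C/C[C@H]2C[C@@H]([C@@H](O)c3ccc(OC(=O)C(C)(C)C)cc3)CO[C@H]2c2ccc(OC(=O)C(C)(C)C)cc2)cc1 | intermediate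
14 | 4-[(2R,3S,5R)-5-[(R)-hydroxy(4-hydroxyphenyl)methyl]-3-[(E)-3-(4-hydroxyphenyl)prop-2-enyl]oxan-2-yl]phenol | Oc1ccc(/C=C/C[C@H]2C[C@@H]([C@@H](O)c3ccc(O)cc3)CO[C@H]2c2ccc(O)cc2)cc1 | target

Total step count: 7. Longest linear sequence: 7 (steps 1 to 7; compound 2 enters three times).

**Steps most likely to fail**

Step 5. The substituted hemiacetal may open too slowly for enamine formation. The new C7 hydroxyl also finds no formyl group to add to, so retro-aldol equilibration may erode the anti selectivity.
- The fallback sets out from 5 and comes back at 11.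
- The second aldol is run on 5 itself with 2 and L-proline, so that it is again a domino aldol/acetalization in which the C7 hydroxyl adds to the C1' formyl group.
- This should give the twofold-symmetric bis-hemiacetal 2,6-di-Ar-3,7-dioxabicyclo[3.3.1]nonane-4,8-diol F1. It is a temporary second ring in which both aryl groups are equatorial and C3 and C5 are bridgeheads that cannot epimerise.
- Takai olefination with one equivalent of CHI3 opens either of the two equivalent hemiacetals to the iodoalkene hemiacetal F2. The surviving monocyclic hemiacetal should hold less free aldehyde than the bicycle.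
- Nozaki-Hiyama-Kishi coupling with 2 through the alkenylchromium dichloride F3 gives 11.

Step 6. Three processes may compete:
- ionisation at C7 or C2;
- loss of the C3 proton from the allyl cation to an aryl diene, whose re-protonation would scramble C3;
- hydride capture at the benzylic terminus C3'.

The fallback sets out from 11 and comes back at 13.
- The reduction is stopped at -78 °C and 12 is isolated. The allylic oxygen is then removed without a cation, by reductive 1,3-transposition.
- A Mitsunobu reaction (PPh3, DEAD, 2-nitrobenzenesulfonylhydrazide, THF, -30 °C) should occur at the unhindered allylic C3' hydroxyl in preference to the C7 hydroxyl, which is flanked by the ring. It gives the allylic sulfonylhydrazine F4.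
- On warming F4 loses sulfinic acid to give the allylic diazene F5. Its retro-ene loss of N2 delivers hydrogen to C1' and leaves the E-styrene of 13.

Step 3. Olefination may also reach C6 through the small share of open hydroxy aldehyde. The Lewis-acidic chromium salts may also trigger beta-elimination of O1 or epimerisation at C3.
- The fallback sets out from 5 and comes back at 8.
- A Wittig reaction of 5 with (triphenylphosphoranylidene)acetaldehyde (CH2Cl2, rt), a stabilised ylide that should take only the free formyl group, gives the E-enal hemiacetal F6.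
- 4-Iodophenol is acylated (PivCl, Et3N) to 4-iodophenyl pivalate F7.
- Nozaki-Hiyama-Kishi addition (CrCl2, NiCl2 cat., DMF) of F7, through the arylchromium dichloride F8, to the formyl group of F6 makes the C3'-aryl bond instead of the C2'-C3' bond and gives 8.

**Further compounds**

F1 | step 5 | 2,6-di-Ar-3,7-dioxabicyclo[3.3.1]nonane-4,8-diol (twofold-symmetric, both Ar equatorial) | OC1[C@H]2C[C@@H]([C@@H](O1)c1ccc(OC(=O)C(C)(C)C)cc1)C(O)O[C@H]2c1ccc(OC(=O)C(C)(C)C)cc1
F2 | step 5 | (2R,3R,5S)-2-Ar-5-[(R)-Ar(hydroxy)methyl]-3-[(E)-2-iodoethenyl]oxan-6-ol | I/C=C/[C@H]1C[C@@H]([C@@H](O)c2ccc(OC(=O)C(C)(C)C)cc2)C(O)O[C@H]1c1ccc(OC(=O)C(C)(C)C)cc1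
F3 | step 5 | alkenylchromium dichloride derived from F2 | Cl[Cr](Cl)/C=C/[C@H]1C[C@@H]([C@@H](O)c2ccc(OC(=O)C(C)(C)C)cc2)C(O)O[C@H]1c1ccc(OC(=O)C(C)(C)C)cc1
F4 | step 6 | N-(C3'-allyl)-2-nitrobenzenesulfonylhydrazine derived from 12 | NN(C(/C=C/[C@H]1C[C@@H]([C@@H](O)c2ccc(OC(=O)C(C)(C)C)cc2)CO[C@H]1c1ccc(OC(=O)C(C)(C)C)cc1)c1ccc(OC(=O)C(C)(C)C)cc1)S(=O)(=O)c1ccccc1[N+](=O)[O-]
F5 | step 6 | allylic diazene derived from F4 | N=NC(/C=C/[C@H]1C[C@@H]([C@@H](O)c2ccc(OC(=O)C(C)(C)C)cc2)CO[C@H]1c1ccc(OC(=O)C(C)(C)C)cc1)c1ccc(OC(=O)C(C)(C)C)cc1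
F6 | step 3 | (E)-3-[(2R,3R)-2-Ar-6-hydroxyoxan-3-yl]prop-2-enal | O=C/C=C/[C@H]1CCC(O)O[C@H]1c1ccc(OC(=O)C(C)(C)C)cc1
F7 | step 3 | 4-iodophenyl pivalate | CC(C)(C)C(=O)Oc1ccc(I)cc1
F8 | step 3 | 4-(pivaloyloxy)phenylchromium dichloride | CC(C)(C)C(=O)Oc1ccc([Cr](Cl)Cl)cc1
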